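The pitfall is to fit one first-order constant to the substrate readings of the green run, which is this same flask followed so far.

- green: substrate 1.5 M; coupling partner 1.2 equiv (fed, over 5.0 h); free catalyst 0.05 mol%; the very flask that is asked about, followed so far; the fed solution adds 1.0 times the starting volume
- flask: substrate 1.5 M; coupling partner 1.20 equiv (fed, over 5.0 h); free catalyst 0.05 mol%; time 50 h; the fed solution adds 1.0 times the starting volume

- green (time / h: target / %, substrate / %, isomer of the product / %): 2.00: 7.4, 95.1, 0.2; 3.00: 8.9, 92.0, 0; 6.00: 17.2, 83.3, 0.6; 10.0: 25.4, 73.2, 1.7; 15.0: 35.2, 61.3, 3.2; 25.0: 53.6, 41.7, 3.7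

(readings scatter by 1 percentage point)

- target is meant together with its crystals
- every charge counts on the volume at the start, and the solution that is fed holds the whole dose
- solid, in amounts per volume of the solution: crystals
- reactions considered so far: coupling partner + free catalyst -> catalyst intermediate A; catalyst intermediate C -> free catalyst + target; target <-> isomer of the product; substrate + catalyst intermediate B -> catalyst intermediate C; crystals <-> target; catalyst intermediate A -> catalyst intermediate B

- the target in the flask at 50 h, as a percentage of the substrate charged
- the substrate in the flask at 50 h, as a percentage of the substrate charged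
- the isomer of the product in the flask at 50 h, as a percentage of the substrate charged

I compare that constant at two moments. On substrate it reads 0.0341 h⁻¹ from 6.00 h to 15.0 h, then 0.0385 h⁻¹ up to 25.0 h. On p, the partner left, which after the feed is substrate plus 20.0% of the substrate charged, it reads 0.0266 h⁻¹ and 0.0276 h⁻¹, which drifts less.

Read from 6.00 h to 25.0 h, p falls at 0.0271 h⁻¹; this is k, the pseudo-first-order constant of partner left. Counted from the full charge, k gives 60.9% at 25.0 h, against 61.7% from the reading. Carried from that reading to 50 h, p is 31.3%, so substrate is 11.3%, and target plus isomer 88.7%.

The weak link is the isomer: its last two readings, 3.2% and 3.7%, lie within the scatter of 1 percentage point, so they do not tell a plateau from a further rise. I therefore hold its ratio to target, 0.0777 over those readings, which gives isomer 6.39% and target 82.3%.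

The forecast says 83% target, 13% substrate and 4.2% isomer, on the ground that “This suggests partner capture by catalyst is rate-limiting”. Its substrate stands above mine and its isomer below mine.

The flask gives 79.5% target, 12.3% substrate and 8.18% isomer.

    coupling partner + free catalyst → catalyst intermediate A (k = 0.500 M⁻¹ s⁻¹)
    catalyst intermediate C → free catalyst + target (k = 0.0545 s⁻¹)
    target ⇌ isomer of the product (K = 0.110, k = 4.77 × 10⁻⁶ s⁻¹)
    substrate + catalyst intermediate B → catalyst intermediate C (k = 0.0485 M⁻¹ s⁻¹)
    crystals ⇌ target, rate k5*(cs5 - [target]) while solid is left; crystals form when [target] > cs5 (solubility = 1.30 M, k = 8.32 × 10⁻⁵ s⁻¹)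
    catalyst intermediate A → catalyst intermediate B (k = 0.0664 s⁻¹)

With k I reckoned partner left at 26.1% of its own charge, and at 50 h this flask holds 27%. The forecast is right within its margins for this flask, and a run at another loading shows what changes that. For the neighbouring flask with 0.02 mol% of free catalyst, I scale k by the loading to 0.0108 h⁻¹. From the charge, that leaves 58.1% of the partner at 50 h, hence substrate 49.8%. That neighbouring flask holds 59% of its partner, and 44.5% target, and its substrate stands at 51.1%.

(All runs are calculated for substances that don't exist; scatter was added.)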